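## The problem

The target 18 is a linear tridepside. Three benzoic acid units are joined head to tail by two aryl ester bonds, from the ring A carboxyl to the C4 oxygen of ring B and from the ring B carboxyl to the C4 oxygen of ring C, which ends in a free salicylic-type acid. There is no stereocentre, so the task is purely constitutional. Rings B and C are both orsellinic acid (11), which can be bought, but ring A cannot. Ring A is a pentasubstituted benzene (carboxyl at C1, methoxy at C2, C4 and C5, methyl at C6, hydrogen only at C3), and its C5 oxygen, wedged between the C4 oxygen and the C6 methyl, is the substituent that substitution of an orsellinate does not place cleanly. The depside bonds are cleaved by hydroxide, alkoxide and amines, and 2-hydroxy-6-methylbenzoic acids decarboxylate on heating or in acid, so all hydrolytic and strongly basic operations must precede the first depside bond and the carboxyl groups must be unmasked under neutral conditions. Each orsellinate carries two phenols of which only the C4 hydroxyl may be acylated; the C2 hydroxyl is hydrogen-bonded to its own ester carbonyl, which should make the distinction innate. The ring A carboxyl is flanked on both sides, so its esters form and hydrolyse slowly. The enabling feature is that C1, C2 and C3 of ring A are the α-carbon, ketone carbon and methyl of an acetoacetate, while C4, C5 and C6 are the ester carbon, α-carbon and β-carbon of a 2-methoxybut-2-enoate: the ring is a cyclohexane-1,3-dione one dehydrogenation short of the arene.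

## Retrosynthesis

**18 from 17.** The last bond cut is the O–CH2 bond of the ring C benzyl ester in 17. A benzyl ester is preferred to a simple alkyl ester because hydrolysis would attack the depside bonds first, whereas hydrogenolysis touches neither them nor the aryl methyl ethers. The forward step only has to be neutral and run at room temperature, since the product is a decarboxylation-prone acid.

**17 from 15 and 12.** The ester bond between the ring B carboxyl and the C4 oxygen of ring C is cut, giving didepside acid 15 and benzyl orsellinate 12. Cutting the A–B bond last instead would save the ring A acid for the final coupling, but it needs a B–C didepside with exactly one free C4 hydroxyl, hence orthogonal protection and extra steps. Growing the chain from ring A outward lets 12 serve twice. The forward reaction must activate 15 although its own C2 hydroxyl is free, and must acylate 12 at C4 only; the hydrogen bond on each C2 hydroxyl is relied on for both.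

**15 from 14, and 14 from 10 and 12.** The same two operations one unit earlier lead to 2,4,5-trimethoxy-6-methylbenzoic acid 10 and a second molecule of 12. Acid 10 has no free hydroxyl, and its di-ortho-substituted, electron-rich carboxyl suits an acylium-type activation, the mode by which such acids are known to esterify phenols.

**12 from 11.** The benzyl–oxygen bond is cut. Orsellinic acid 11 is alkylated at the carboxylate only, because a hydrogencarbonate base ionises the acid but not the phenols.

**10 from 9, and 9 from 8.** The acid comes from methyl ester 9 by saponification, placed here because no depside bond exists yet. Ester 9 comes from phenol 8 by cutting the C2 O–CH3 bond; exhaustive O-methylation is safe because every ring A oxygen ends as a methyl ether.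

**8 from 6.** The arene is traced back to cyclohexane-1,3-dione 6, which already holds every carbon and oxygen of ring A and lies one formal dehydrogenation below it. Oxygenating an aromatic orsellinate at C5 would instead raise a C3 versus C5 question on a crowded ring. The forward step needs an oxidant that dehydrogenates faster than the C5 methoxy group is lost by elimination.

**6 from 3 and 4 (key disconnection).** The C1–C6 and C3–C4 bonds are cut through open-chain adduct 5, giving methyl (Z)-2-methoxybut-2-enoate 3 and methyl acetoacetate 4. This is the only pairing of two four-carbon esters that delivers carboxyl, both ring oxygens, the C5 methoxy and the C6 methyl in one ring-forming operation. The forward reaction must achieve a Michael addition to an acceptor deactivated by its α-methoxy group, followed by a Claisen closure.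

**3 from 1 and 2.** The C=C bond is cut to methyl 2-(dimethoxyphosphoryl)-2-methoxyacetate 1 and acetaldehyde 2, a one-step olefination. Its geometric outcome is immaterial, because both alkene carbons become sp3 in the annulation.

## Roads not taken

**Alternative 1:** This road cuts the ring B C1–carbonyl bond together with the carbonyl–oxygen bond to ring C. It would give A1, the benzyl ester and ring B benzyl ether of 18, in one operation from aryl iodide A2 (3-(benzyloxy)-4-iodo-5-methylphenyl 2,4,5-trimethoxy-6-methylbenzoate), carbon monoxide (A3) and the C4 phenoxide of 12. A zerovalent palladium catalyst with a wide-bite-angle diphosphine would insert into the C–I bond, A3 would insert, and the phenoxide would capture the acylpalladium.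

- Merits: no ring B salicylic acid is ever made or activated, and the ring B hydroxyl is masked by a group that leaves in the final hydrogenolysis.
- Weak points: the iodide sits between a benzyloxy and a methyl group on an electron-rich ring, so oxidative addition and the final C–O bond formation are both hindered. A phenoxide at elevated temperature can transfer the ring A acyl group from the existing depside bond. A2 needs regioselective iodination and differentiation of the two orcinol oxygens.
- Comparison: the method does nothing for ring A, so 10 is required anyway. For the B–C bond alone it is arguably the safer construction, since it avoids the free-hydroxy acid 15. The chosen plan sets against this two purchased orsellinate units used unchanged, no metal-catalysed step under pressure, and a protected variant held in reserve.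

**Alternative 2:** This road builds ring C by benzannulation. A4 (benzyl 2-hydroxy-6-methyl-4-(triisopropylsilyloxy)benzoate) would arise from diazo ketone A5 (benzyl (E)-5-diazo-3-methyl-4-oxopent-2-enoate) and siloxyalkyne A6 ((triisopropylsilyloxy)ethyne). The sequence is photochemical Wolff rearrangement to a vinylketene, [2+2] addition of the alkyne, four-electron ring opening and six-electron ring closure.

- Merits: complete regiocontrol, and the two ring C oxygens emerge differentiated.
- Weak points: ring C is orsellinic acid, and A4 after desilylation is simply 12, which the chosen plan reaches in one step from 11. A diazo transfer, a photochemical step and a sensitive alkyne would be spent on a purchasable ring.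
- Comparison: the differentiation it offers is already supplied by the hydrogen bond in 12. It would be the better road only if ring C had to be varied or labelled. Ring A, the real problem, is left open.

**Alternative 3:** This road keeps ring A aromatic and installs the C5 oxygen last. A7 (methyl 2-hydroxy-4-methoxy-6-methylbenzoate) would be oxidised at a carbon anode in an alcoholic electrolyte to the para-quinone monoketal A8 (methyl 3,3,4-trimethoxy-2-methyl-6-oxocyclohexa-1,4-diene-1-carboxylate). Mild reduction of A8 would give 8.

- Merits: it starts from an orsellinate, needs no aromatisation, uses no stoichiometric oxidant, and reaches 8 in a step count at least equal to that of steps 1 to 3 here. In step economy to 8 it is as good as the chosen plan, and it removes the aromatisation risk entirely.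
- Weak points: the phenol is deactivated by its hydrogen-bonded ester. The para position is flanked by the C6 methyl and the C4 methoxy, so ortho attack at C3 and benzylic oxidation of the methyl compete. Four electrons must pass without over-oxidation.
- Comparison: the chosen plan sets against it that the position of every ring A substituent is fixed by the choice of two building blocks, with no site selectivity to be won on a crowded arene, and that only ordinary base chemistry in ordinary glassware is needed.

Key step: step 2

Remarks on the chemistry (assumptions):
- Methyl acetoacetate with NaOMe in MeOH is used so that base, leaving group and both esters are all methyl or methoxide and no ester scrambling can occur.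
- The Z isomer of 3 is the expected main olefination product; any E isomer gives the same 6 and is not separated.
- The aromatisation is expected to leave the C2 hydroxyl free and deliver the C4 oxygen as its methyl ether; any material with a free C4 hydroxyl converges on 9 in step 4.

## Route

Step 1
Reactants: 1 methyl 2-(dimethoxyphosphoryl)-2-methoxyacetate; 2 acetaldehyde
Product: 3 methyl (Z)-2-methoxybut-2-enoate
Conditions: NaH, THF, 0 °C; then MeCHO (excess), 0 °C to rt
Reagents that add atoms: none
Why: Horner–Wadsworth–Emmons olefination of a stabilised α-alkoxy phosphonate anion with an unhindered aldehyde; the ester ends trans to the β-methyl (Z descriptor), and the geometry is of no consequence for step 2.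

Step 2
Reactants: 4 methyl acetoacetate; 3 methyl (Z)-2-methoxybut-2-enoate
Product: 6 methyl 5-methoxy-6-methyl-2,4-dioxocyclohexane-1-carboxylate (mixture of diastereomers and enol forms), via Michael adduct 5 (not isolated)
Conditions: NaOMe (1.1 equiv), MeOH (concentrated), reflux, 24–48 h; then 1 M HCl, 0 °C
Reagents that add atoms: none
Why: Methoxide converts 4 into its stabilised enolate, which adds through the α-carbon to the β-carbon of 3 (C1–C6 bond); the α-methoxy ester enolate formed is protonated by the solvent to give 5. Equilibrium deprotonation of the acetyl methyl of 5 gives the terminal enolate, which attacks the ester carbonyl next to the methoxy-bearing carbon in a 6-(enolendo)-exo-trig Claisen (Dieckmann-type) closure (C3–C4 bond) and expels methoxide. The cyclic tricarbonyl product is far more acidic than methanol and is held as its delocalised enolate, which draws the reversible Michael and Claisen equilibria forward until acid releases 6. The closest known reaction is the alkoxide-mediated Michael–Claisen annulation of acetoacetates with crotonates to dihydroorsellinates; the α-methoxy group only lowers the electrophilicity of the acceptor, hence the long reflux at high concentration. The three stereocentres formed (C1, C5, C6) are not controlled and need not be, because all become sp2 carbons in step 3. Only constitutional selectivity is required: the α-carbon is the most acidic site and performs the Michael step, and afterwards only the acetyl methyl can reach the remaining ester through a six-membered transition state, closure from the α-carbon being a four-membered ring.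

Step 3
Reactants: 6 methyl 5-methoxy-6-methyl-2,4-dioxocyclohexane-1-carboxylate
Product: 8 methyl 2-hydroxy-4,5-dimethoxy-6-methylbenzoate, via vinylogous methyl ester 7 (not isolated)
Conditions: I2 (1.2 equiv), MeOH, reflux; then aq. Na2S2O3
Reagents that add atoms: methanol, CO
Why: Iodine–methanol oxidative aromatisation, known for cyclohexenones and cyclohexane-1,3-diones: the C4 carbonyl, which is not part of the hydrogen-bonded β-keto ester, is etherified to 7 by the HI formed, and α-iodination followed by loss of HI and tautomerisation gives the arene. The C2 hydroxyl stays free because it is chelated to the ester.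

Step 4
Reactants: 8 methyl 2-hydroxy-4,5-dimethoxy-6-methylbenzoate
Product: 9 methyl 2,4,5-trimethoxy-6-methylbenzoate
Conditions: MeI, K2CO3, DMF, 50 °C
Reagents that add atoms: iodomethane, CI
Why: Williamson ether synthesis; the chelated ortho-hydroxyl of orsellinate-type esters is methylated under these mildly forcing carbonate conditions.

Step 5
Reactants: 9 methyl 2,4,5-trimethoxy-6-methylbenzoate
Product: 10 2,4,5-trimethoxy-6-methylbenzoic acid
Conditions: KOH, DMSO–H2O, 90 °C; then 1 M HCl, 0 °C
Reagents that add atoms: potassium hydroxide, [K+].[OH-]
Why: Saponification of a di-ortho-substituted benzoate with poorly solvated hydroxide, as used for 2,4-dimethoxy-6-methylbenzoates; the aryl methyl ethers are inert, and cold acidification avoids protodecarboxylation of the electron-rich acid.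

Step 6
Reactants: 11 orsellinic acid (2,4-dihydroxy-6-methylbenzoic acid)
Product: 12 benzyl orsellinate (benzyl 2,4-dihydroxy-6-methylbenzoate)
Conditions: BnBr, KHCO3, DMF, rt
Reagents that add atoms: benzyl bromide, BrCc1ccccc1
Why: SN2 alkylation of the carboxylate; hydrogencarbonate ionises the acid but not the phenols, and room temperature avoids decarboxylation.

Step 7
Reactants: 10 2,4,5-trimethoxy-6-methylbenzoic acid; 12 benzyl orsellinate
Product: 14 benzyl 2-hydroxy-6-methyl-4-[(2,4,5-trimethoxy-6-methylbenzoyl)oxy]benzoate, via mixed trifluoroacetic anhydride 13 (not isolated)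
Conditions: (CF3CO)2O, toluene, rt
Reagents that add atoms: none
Why: Mixed-anhydride esterification as used in depside synthesis: the hindered, electron-rich acyl group is transferred through an acylium-like species to the free C4 hydroxyl of 12. The C2 hydroxyl is hydrogen-bonded to the benzyl ester carbonyl and does not react.

Step 8
Reactants: 14 benzyl 2-hydroxy-6-methyl-4-[(2,4,5-trimethoxy-6-methylbenzoyl)oxy]benzoate
Product: 15 2-hydroxy-6-methyl-4-[(2,4,5-trimethoxy-6-methylbenzoyl)oxy]benzoic acid
Conditions: H2 (1 atm), 10% Pd/C, EtOAc, rt
Reagents that add atoms: none
Why: Hydrogenolysis of a benzyl ester; aryl esters, aryl methyl ethers and the phenol are untouched, and the neutral room-temperature conditions spare the acid from decarboxylation.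

Step 9
Reactants: 15 2-hydroxy-6-methyl-4-[(2,4,5-trimethoxy-6-methylbenzoyl)oxy]benzoic acid; 12 benzyl orsellinate
Product: 17 benzyl 2-hydroxy-4-({2-hydroxy-6-methyl-4-[(2,4,5-trimethoxy-6-methylbenzoyl)oxy]benzoyl}oxy)-6-methylbenzoate, via mixed trifluoroacetic anhydride 16 (not isolated)
Conditions: (CF3CO)2O, toluene, rt
Reagents that add atoms: none
Why: The same mixed-anhydride depside esterification, of the kind applied to 2-hydroxybenzoic acids whose chelated, flanked ortho-hydroxyl is a poor nucleophile; any aryl trifluoroacetate formed there is cleaved on aqueous work-up. The unhindered C4 hydroxyl of 12 captures the acyl group.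

Step 10
Reactants: 17 benzyl 2-hydroxy-4-({2-hydroxy-6-methyl-4-[(2,4,5-trimethoxy-6-methylbenzoyl)oxy]benzoyl}oxy)-6-methylbenzoate
Product: 18 2-hydroxy-4-({2-hydroxy-6-methyl-4-[(2,4,5-trimethoxy-6-methylbenzoyl)oxy]benzoyl}oxy)-6-methylbenzoic acid (target)
Conditions: H2 (1 atm), 10% Pd/C, EtOAc, rt
Reagents that add atoms: none
Why: Hydrogenolysis of the benzyl ester under neutral conditions leaves both depside bonds and all ethers intact and frees the terminal acid without heat or acid.

## Compound list

1 | methyl 2-(dimethoxyphosphoryl)-2-methoxyacetate | COC(C(=O)OC)P(=O)(OC)OC | starting material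
2 | acetaldehyde | CC=O | starting material
3 | methyl (Z)-2-methoxybut-2-enoate | C/C=C(\OC)C(=O)OC | intermediate
4 | methyl acetoacetate (methyl 3-oxobutanoate) | COC(=O)CC(C)=O | starting material
5 | dimethyl 2-acetyl-4-methoxy-3-methylpentanedioate (Michael adduct, mixture of diastereomers) | COC(=O)C(C(C)=O)C(C)C(OC)C(=O)OC | intermediate (not isolated)
6 | methyl 5-methoxy-6-methyl-2,4-dioxocyclohexane-1-carboxylate (mixture of diastereomers and enol forms) | COC(=O)C1C(C)C(OC)C(=O)CC1=O | intermediate
7 | methyl 4,5-dimethoxy-6-methyl-2-oxocyclohex-3-ene-1-carboxylate (mixture of diastereomers) | COC(=O)C1C(C)C(OC)C(OC)=CC1=O | intermediate (not isolated)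
8 | methyl 2-hydroxy-4,5-dimethoxy-6-methylbenzoate | COC(=O)c1c(C)c(OC)c(OC)cc1O | intermediate
9 | methyl 2,4,5-trimethoxy-6-methylbenzoate | COC(=O)c1c(C)c(OC)c(OC)cc1OC | intermediate
10 | 2,4,5-trimethoxy-6-methylbenzoic acid | COc1cc(OC)c(C(=O)O)c(C)c1OC | intermediate
11 | orsellinic acid (2,4-dihydroxy-6-methylbenzoic acid) | Cc1cc(O)cc(O)c1C(=O)O | starting material
12 | benzyl orsellinate (benzyl 2,4-dihydroxy-6-methylbenzoate) | Cc1cc(O)cc(O)c1C(=O)OCc1ccccc1 | intermediate
13 | 2,4,5-trimethoxy-6-methylbenzoic trifluoroacetic anhydride | COc1cc(OC)c(C(=O)OC(=O)C(F)(F)F)c(C)c1OC | intermediate (not isolated)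
14 | benzyl 2-hydroxy-6-methyl-4-[(2,4,5-trimethoxy-6-methylbenzoyl)oxy]benzoate | COc1cc(OC)c(C(=O)Oc2cc(C)c(C(=O)OCc3ccccc3)c(O)c2)c(C)c1OC | intermediate
15 | 2-hydroxy-6-methyl-4-[(2,4,5-trimethoxy-6-methylbenzoyl)oxy]benzoic acid | COc1cc(OC)c(C(=O)Oc2cc(C)c(C(=O)O)c(O)c2)c(C)c1OC | intermediate
16 | 2-hydroxy-6-methyl-4-[(2,4,5-trimethoxy-6-methylbenzoyl)oxy]benzoic trifluoroacetic anhydride | COc1cc(OC)c(C(=O)Oc2cc(C)c(C(=O)OC(=O)C(F)(F)F)c(O)c2)c(C)c1OC | intermediate (not isolated)
17 | benzyl 2-hydroxy-4-({2-hydroxy-6-methyl-4-[(2,4,5-trimethoxy-6-methylbenzoyl)oxy]benzoyl}oxy)-6-methylbenzoate | COc1cc(OC)c(C(=O)Oc2cc(C)c(C(=O)Oc3cc(C)c(C(=O)OCc4ccccc4)c(O)c3)c(O)c2)c(C)c1OC | intermediate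
18 | 2-hydroxy-4-({2-hydroxy-6-methyl-4-[(2,4,5-trimethoxy-6-methylbenzoyl)oxy]benzoyl}oxy)-6-methylbenzoic acid | COc1cc(OC)c(C(=O)Oc2cc(C)c(C(=O)Oc3cc(C)c(C(=O)O)c(O)c3)c(O)c2)c(C)c1OC | target

## Step count and least certain steps

Total step count: 10. Longest linear sequence: 9 steps (steps 1 to 5 and 7 to 10, from 1 to 18); step 6 is a one-step branch.

**Step 2 (key step).** The most likely failure is slow conjugate addition to the α-methoxy enoate, so that retro-Michael reaction and reversible self-condensation of 4 dominate and conversion stays low. The fallback keeps the ring and the C1–C6 Michael bond but changes to the malonate–enone pairing, in which the acceptor is a ketone.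
- It sets out from 3: i-PrMgCl and MeNH(OMe)·HCl in THF at −20 °C give (Z)-N,2-dimethoxy-N-methylbut-2-enamide F1.
- MeMgBr converts this into (Z)-3-methoxypent-3-en-2-one F2.
- F2 with dimethyl malonate and NaOMe in refluxing MeOH undergoes Michael addition, then Claisen closure of the ketone methyl onto a malonate ester, and comes back to the route at 6.

**Step 3.** The risk is acid-promoted elimination of methanol across C5–C6 in hot methanolic HI, a redox-neutral aromatisation that would delete the C5 oxygen. Incomplete dehydrogenation or iodination of the electron-rich ring at C3 are lesser risks. The fallback replaces the hot iodine–methanol step by bromination–dehydrobromination at room temperature.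
- It sets out from 6: Br2 (2 equiv) in AcOH gives methyl 3-bromo-2,4-dihydroxy-5-methoxy-6-methylbenzoate F3.
- H2, Pd/C and NaOAc in MeOH remove the bromine to give methyl 2,4-dihydroxy-5-methoxy-6-methylbenzoate F4.
- The conditions of step 4 with more MeI methylate both phenols and rejoin the route at 9.

**Step 9.** The risk is self-acylation of activated 15 through its own free C2 hydroxyl (oligomer formation), C-acylation of 12, or decarboxylation of 15 before it couples. The fallback masks the ring B hydroxyl. It sets out from 10 and 11 and comes back at 18.
- Allyl bromide and KHCO3 in DMF convert 11 into allyl 2,4-dihydroxy-6-methylbenzoate F7.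
- Coupling with 10 as in step 7 gives allyl 2-hydroxy-6-methyl-4-[(2,4,5-trimethoxy-6-methylbenzoyl)oxy]benzoate F8.
- BnBr and K2CO3 in acetone give allyl 2-(benzyloxy)-6-methyl-4-[(2,4,5-trimethoxy-6-methylbenzoyl)oxy]benzoate F9.
- Pd(PPh3)4 with sodium 4-toluenesulfinate removes the allyl group to give 2-(benzyloxy)-6-methyl-4-[(2,4,5-trimethoxy-6-methylbenzoyl)oxy]benzoic acid F10, whose activation meets no free phenol.
- Coupling with 12 gives benzyl 4-({2-(benzyloxy)-6-methyl-4-[(2,4,5-trimethoxy-6-methylbenzoyl)oxy]benzoyl}oxy)-2-hydroxy-6-methylbenzoate F11 (the same constitution as A1).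
- One hydrogenolysis removes both benzyl groups and gives 18.

**Step 5.** The risk is sluggish attack of hydroxide at the doubly flanked carbonyl, with prolonged heating bringing partial ether cleavage, or protodecarboxylation on acidification. The fallback avoids hydroxide attack by a redox detour.
- It sets out from 9: LiAlH4 in THF gives (2,4,5-trimethoxy-6-methylphenyl)methanol F5.
- MnO2 in CH2Cl2 gives 2,4,5-trimethoxy-6-methylbenzaldehyde F6.
- NaClO2, NaH2PO4 and 2-methylbut-2-ene in aqueous t-BuOH oxidise F6 to the acid, rejoining the route at 10.

## Further compounds

F1 | step 2 | (Z)-N,2-dimethoxy-N-methylbut-2-enamide | C/C=C(\OC)C(=O)N(C)OC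
F2 | step 2 | (Z)-3-methoxypent-3-en-2-one | C/C=C(\OC)C(C)=O
F3 | step 3 | methyl 3-bromo-2,4-dihydroxy-5-methoxy-6-methylbenzoate | COC(=O)c1c(C)c(OC)c(O)c(Br)c1O
F4 | step 3 | methyl 2,4-dihydroxy-5-methoxy-6-methylbenzoate | COC(=O)c1c(C)c(OC)c(O)cc1O
F5 | step 5 | (2,4,5-trimethoxy-6-methylphenyl)methanol | COc1cc(OC)c(CO)c(C)c1OC
F6 | step 5 | 2,4,5-trimethoxy-6-methylbenzaldehyde | COc1cc(OC)c(C=O)c(C)c1OC
F7 | step 9 | allyl 2,4-dihydroxy-6-methylbenzoate | Cc1cc(O)cc(O)c1C(=O)OCC=C
F8 | step 9 | allyl 2-hydroxy-6-methyl-4-[(2,4,5-trimethoxy-6-methylbenzoyl)oxy]benzoate | COc1cc(OC)c(C(=O)Oc2cc(C)c(C(=O)OCC=C)c(O)c2)c(C)c1OC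
F9 | step 9 | allyl 2-(benzyloxy)-6-methyl-4-[(2,4,5-trimethoxy-6-methylbenzoyl)oxy]benzoate | COc1cc(OC)c(C(=O)Oc2cc(C)c(C(=O)OCC=C)c(OCc3ccccc3)c2)c(C)c1OC
F10 | step 9 | 2-(benzyloxy)-6-methyl-4-[(2,4,5-trimethoxy-6-methylbenzoyl)oxy]benzoic acid | COc1cc(OC)c(C(=O)Oc2cc(C)c(C(=O)O)c(OCc3ccccc3)c2)c(C)c1OC
F11 | step 9 | benzyl 4-({2-(benzyloxy)-6-methyl-4-[(2,4,5-trimethoxy-6-methylbenzoyl)oxy]benzoyl}oxy)-2-hydroxy-6-methylbenzoate | COc1cc(OC)c(C(=O)Oc2cc(C)c(C(=O)Oc3cc(C)c(C(=O)OCc4ccccc4)c(O)c3)c(OCc3ccccc3)c2)c(C)c1OC
A1 | alternative 1 | benzyl 4-({2-(benzyloxy)-6-methyl-4-[(2,4,5-trimethoxy-6-methylbenzoyl)oxy]benzoyl}oxy)-2-hydroxy-6-methylbenzoate | COc1cc(OC)c(C(=O)Oc2cc(C)c(C(=O)Oc3cc(C)c(C(=O)OCc4ccccc4)c(O)c3)c(OCc3ccccc3)c2)c(C)c1OC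
A2 | alternative 1 | 3-(benzyloxy)-4-iodo-5-methylphenyl 2,4,5-trimethoxy-6-methylbenzoate | COc1cc(OC)c(C(=O)Oc2cc(C)c(I)c(OCc3ccccc3)c2)c(C)c1OC
A3 | alternative 1 | carbon monoxide | [C-]#[O+]
A4 | alternative 2 | benzyl 2-hydroxy-6-methyl-4-(triisopropylsilyloxy)benzoate | Cc1cc(O[Si](C(C)C)(C(C)C)C(C)C)cc(O)c1C(=O)OCc1ccccc1
A5 | alternative 2 | benzyl (E)-5-diazo-3-methyl-4-oxopent-2-enoate | O=C(OCc1ccccc1)/C=C(\C)C(=O)C=[N+]=[N-]
A6 | alternative 2 | (triisopropylsilyloxy)ethyne | C#CO[Si](C(C)C)(C(C)C)C(C)C
A7 | alternative 3 | methyl 2-hydroxy-4-methoxy-6-methylbenzoate | COC(=O)c1c(C)cc(OC)cc1O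
A8 | alternative 3 | methyl 3,3,4-trimethoxy-2-methyl-6-oxocyclohexa-1,4-diene-1-carboxylate | COC(=O)C1=C(C)C(OC)(OC)C(OC)=CC1=O
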